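**Plan**
- Cuts: first the exocyclic C5=CH bond of the triene linker (Knoevenagel), which separates a dione half (C1–C8a) from a dienal carbinol half (C1'–C8a'); then the two orsellinate C–O bonds; then, in each half, the pyran bond O2–C3, the C4–C4a bond (Sonogashira) and, in one operation, C8–C8a with C4a–I (iodide addition/aldol of an ynoate aldehyde).
- Forward: one lactone gives an acetonide lactol that feeds two branches; in each, carbocycle B (B') closes first and pyran A (A') second, by 6-endo oxa-Michael addition to an alkynyl enone; the halves are joined at C5, C7–OH is acylated and all silyl groups are removed.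
- Stereochemistry: 2-C-methyl-D-erythrono-1,4-lactone is the only chiral source. The carbinol half keeps its C2/C3 as C7'/C6' (C1 becomes C8', C4 becomes C5'); the dione half reads the same quaternary carbon the other way round (C1 is propargylated and becomes C6, C3 becomes the C8 aldehyde after glycol cleavage), which gives 7S.
- Enabling feature: in ring B' of the carbinol half, C8a' carries the one-carbon branch C1' and is bonded to the C8' carbonyl carbon, while its alkene partner C4a' is the sp2 carbon that must later be joined to C4'. Ring B' is therefore a cyclic 3-iodo-2-(1-hydroxyalkyl)acrylate in latent form, the product type of an iodide-triggered aldol between an ynoate and an aldehyde; ring B of the dione half has the same pattern.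

Key step: step 9

Assumption: atoms are numbered as in isochromene (unprimed in the dione half, primed in the carbinol half), the target is 7S,6'R,7'R as its SMILES encodes, and compounds 1 and 20 are taken as purchasable.

**Route**

Step 1
Reactants: 1 2-C-methyl-D-erythrono-1,4-lactone
Product: 2 2,3-O-isopropylidene-2-C-methyl-D-erythrono-1,4-lactone (cis-fused acetonide lactone)
Conditions: 2,2-dimethoxypropane, TsOH·H2O (cat.), acetone, rt
Reagents that add atoms: 2,2-dimethoxypropane, COC(C)(C)OC
Why: Acid-catalysed transketalisation of a cis-1,2-diol on a five-membered ring should give the cis-fused dioxolane without touching either stereocentre.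

Step 2
Reactants: 2 acetonide lactone
Product: 3 lactol (2,3-O-isopropylidene-2-C-methyl-D-erythrofuranose, both anomers)
Conditions: i-Bu2AlH (1.1 equiv), CH2Cl2, −78 °C; aq. potassium sodium tartrate
Reagents that add atoms: none
Why: Partial reduction of a γ-lactone at low temperature stops at the aluminium hemiacetal, which gives the lactol on work-up.

Step 3
Reactants: 3 lactol
Product: 4 vinyl alcohol, [(4R,5S)-5-ethenyl-2,2,5-trimethyl-1,3-dioxolan-4-yl]methanol
Conditions: Ph3PCH3Br, KOt-Bu (3 equiv each), THF, 0 °C to rt
Reagents that add atoms: methyltriphenylphosphonium bromide, C[P+](c1ccccc1)(c1ccccc1)c1ccccc1.[Br-]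
Why: Wittig methylenation of the open hydroxy-aldehyde form turns the future C8' into a vinyl group (a latent aldehyde) and frees the C5' hydroxyl; the α-carbon is quaternary and cannot epimerise.

Step 4
Reactants: 4 vinyl alcohol
Product: 5 primary triflate of 4
Conditions: (CF3SO2)2O, pyridine, CH2Cl2, −78 to −20 °C; used at once
Reagents that add atoms: trifluoromethanesulfonic anhydride, O=S(=O)(OS(=O)(=O)C(F)(F)F)C(F)(F)F
Why: Sulfonylation of the primary alcohol gives the leaving group needed at the β-oxygenated C5', and with C8' masked as an alkene no carbonyl oxygen can displace it intramolecularly.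

Step 5
Reactants: 5 triflate; 6 trimethylsilylacetylene
Product: 8 silyl alkyne (C5'–C4a' bond formed), via lithium (trimethylsilyl)acetylide 7 (not isolated)
Conditions: 6, n-BuLi, THF, −78 °C; then 5, DMPU, −78 to −20 °C
Reagents that add atoms: none
Why: SN2 displacement of a primary triflate by a lithium acetylide in a dipolar cosolvent is a standard alkylation and leaves C6' untouched.

Step 6
Reactants: 8 silyl alkyne
Product: 9 terminal alkyne, (4S,5R)-4-ethenyl-2,2,4-trimethyl-5-(prop-2-yn-1-yl)-1,3-dioxolane
Conditions: K2CO3, MeOH, rt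
Reagents that add atoms: none
Why: Methoxide-mediated protodesilylation of an alkynylsilane is mild and selective.

Step 7
Reactants: 9 terminal alkyne; 10 methyl chloroformate
Product: 12 ynoate alkene, via lithium acetylide 11 (not isolated)
Conditions: n-BuLi, THF, −78 °C; then ClCO2Me, −78 to 0 °C
Reagents that add atoms: none
Why: Acylation of a lithium acetylide with a chloroformate installs C1' as the ester and makes C8a'≡C4a' a conjugate acceptor.

Step 8
Reactants: 12 ynoate alkene
Product: 14 ynoate aldehyde, via secondary ozonide 13 (not isolated)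
Conditions: O3, CH2Cl2, −78 °C (stopped at first excess); then Me2S, −78 °C to rt
Reagents that add atoms: ozone, [O-][O+]=O
Why: Ozonolysis of the monosubstituted alkene is far faster than attack on the electron-poor conjugated alkyne, and Me2S (not a phosphine, which would add to the ynoate) reduces the ozonide to the non-enolisable C8' aldehyde.

Step 9
Reactants: 14 ynoate aldehyde
Product: 16 ring B' iodo enoate carbinol, via magnesium iodoallenolate 15 (not isolated)
Conditions: MgI2·OEt2 (1.5 equiv), CH2Cl2, −20 to 0 °C, anhydrous; aq. NH4Cl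
Reagents that add atoms: magnesium diiodide, [Mg+2].[I-].[I-]
Why: Coordination of MgI2 to the ynoate ester lets iodide attack C4a' in a conjugate sense, and the magnesium 3-iodoallenolate 15 so formed is intercepted at its central carbon C8a' by the tethered C8' aldehyde, so that C4a'–I and C8a'–C8' are made in one operation. The closest known reactions are the MgI2-mediated three-component β-iodo Morita–Baylis–Hillman coupling of ynoates with aldehydes and the MgI2 iodo-aldol cyclisation of enoate aldehydes. Ring B' closes by a 6-(enolexo)-exo-trig aldol in which the allenic C8a'=C4a' bond becomes the endocyclic alkene; the aldehyde hangs from C4a' through C5', so the new bond can only form cis to C5', which places iodine cis to the ester. The one new stereocentre, the C8' carbinol, needs no control because both epimers give the same ketone in step 12, and C6'/C7' are not involved. The step needs 1,4- rather than 1,2-addition of iodide and aldol capture rather than protonation of the allenolate: the soft nucleophile and the conjugated ester should secure the first, the chelated six-membered transition state under anhydrous conditions the second, and the aldehyde cannot enolise because C7' is quaternary. MgI2 is a mild Lewis acid and should leave the acetonide intact at or below 0 °C.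

Step 10
Reactants: 16 iodo enoate carbinol
Product: 17 iodo diol (C1' and C8' hydroxyls)
Conditions: i-Bu2AlH (3.5 equiv), CH2Cl2, −78 °C; aq. potassium sodium tartrate
Reagents that add atoms: none
Why: 1,2-Reduction of the enoate gives the allylic alcohol that supplies C1'–O2', and the vinyl iodide is inert to the hydride at low temperature.

Step 11
Reactants: 17 iodo diol
Product: 18 C1' silyl ether
Conditions: t-BuMe2SiCl (1.05 equiv), imidazole, CH2Cl2, 0 °C
Reagents that add atoms: tert-butyldimethylsilyl chloride, CC(C)(C)[Si](C)(C)Cl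
Why: The primary allylic hydroxyl is silylated much faster than the secondary C8' carbinol, which sits next to the quaternary C7'.

Step 12
Reactants: 18 silyl ether
Product: 19 iodo enone (C8' ketone)
Conditions: Dess–Martin periodinane, pyridine, CH2Cl2, 0 °C to rt
Reagents that add atoms: none
Why: Oxidation of the secondary allylic alcohol merges both C8' epimers and installs the carbonyl that later polarises the alkyne for pyran closure.

Step 13
Reactants: 19 iodo enone; 20 (E)-pent-2-en-4-yn-1-ol
Product: 21 enynyl enone (C4a'–C4' bond formed)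
Conditions: Pd(PPh3)2Cl2 (5 mol %), CuI (10 mol %), Et3N, THF, rt
Reagents that add atoms: none
Why: Sonogashira coupling of a β-iodo enone is fast, and a tertiary amine base avoids addition–elimination at C4a'.

Step 14
Reactants: 21 enynyl enone
Product: 23 pyranone alcohol (rings A' and B' with the C6'/C7' acetonide), via hydroxymethyl ynenone 22 (not isolated)
Conditions: Bu4NF (1.1 equiv), THF, 0 °C to rt
Reagents that add atoms: none
Why: Fluoride frees the C1' alkoxide, which should add to C3', the δ-carbon of the C8'-ketone-conjugated enyne (1,6-oxa-Michael, 6-endo-dig), to give the 2H-pyran as a vinylogous ester, whereas 5-exo attack at C4' would build charge where the carbonyl cannot stabilise it.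

Step 15
Reactants: 23 pyranone alcohol
Product: 24 dienal acetonide
Conditions: MnO2 (activated, excess), CH2Cl2, rt
Reagents that add atoms: none
Why: MnO2 oxidises the only free, allylic hydroxyl to the (E)-enal without isomerising the alkene.

Step 16
Reactants: 24 dienal acetonide
Product: 25 diol dienal, (2E)-3-[(6R,7R)-6,7-dihydroxy-7-methyl-8-oxo-5,6,7,8-tetrahydro-1H-isochromen-3-yl]prop-2-enal
Conditions: CF3CO2H, H2O, CH2Cl2, 0 °C to rt
Reagents that add atoms: none
Why: Aqueous acid hydrolyses the acetonide, while the pyran enol ether, conjugated to both the ketone and the enal, is too electron-poor to be protonated and opened.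

Step 17
Reactants: 26 orsellinic acid
Product: 27 tert-butyldimethylsilyl 2,4-bis(tert-butyldimethylsilyloxy)-6-methylbenzoate
Conditions: t-BuMe2SiCl (3.3 equiv), imidazole, DMF, rt
Reagents that add atoms: tert-butyldimethylsilyl chloride, CC(C)(C)[Si](C)(C)Cl
Why: Exhaustive silylation masks both phenols with a fluoride-labile group, the only kind compatible with the allylic acetate and polyene of the final product.

Step 18
Reactants: 27 tris-silyl orsellinate
Product: 28 2,4-bis(tert-butyldimethylsilyloxy)-6-methylbenzoyl chloride
Conditions: (COCl)2, DMF (cat.), CH2Cl2, 0 °C to rt; used crude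
Reagents that add atoms: oxalyl chloride, O=C(Cl)C(=O)Cl
Why: Silyl esters are converted directly into acid chlorides by the Vilsmeier chloride under neutral conditions, so the aryl silyl ethers survive.

Step 19
Reactants: 25 diol dienal; 28 aroyl chloride
Product: 29 C6' ester (C7' hydroxyl free)
Conditions: 28 (1.5 equiv), DMAP, Et3N, CH2Cl2, rt
Reagents that add atoms: none
Why: DMAP-catalysed acylation should take the secondary C6' hydroxyl only, since the tertiary C7' hydroxyl is far more hindered, and O-acylation retains configuration.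

Step 20
Reactants: 29 C6' ester
Product: 30 carbinol-half dienal with C7' triethylsilyl ether
Conditions: Et3SiOSO2CF3, 2,6-lutidine, CH2Cl2, −78 °C
Reagents that add atoms: triethylsilyl trifluoromethanesulfonate, CC[Si](CC)(CC)OS(=O)(=O)C(F)(F)F
Why: A silyl triflate caps the tertiary hydroxyl at low temperature, so that C7–OH of the other half is the only free hydroxyl when it is acylated in step 35.

Step 21
Reactants: 3 lactol; 31 propargyl bromide
Product: 33 homopropargylic diol (new C6 carbinol), via allenylzinc bromide 32 (not isolated)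
Conditions: Zn, THF/sat. aq. NH4Cl, 0 °C to rt
Reagents that add atoms: none
Why: Barbier propargylation (SE2' attack of allenylzinc on the open aldehyde form) makes the C5–C6 bond, and Felkin–Anh approach anti to the dioxolane oxygen and past methyl instead of the ring carbon should favour the 6S carbinol, a centre that is later oxidised away.

Step 22
Reactants: 33 homopropargylic diol
Product: 34 bis-acetonide alkyne (O6/O7 acetonide and terminal acetonide)
Conditions: 2,2-dimethoxypropane, camphorsulfonic acid (cat.), acetone, rt
Reagents that add atoms: 2,2-dimethoxypropane, COC(C)(C)OC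
Why: Under equilibrating acid the four contiguous oxygens should settle as the two dioxolanes, which moves the original acetonide onto O6/O7 and ties the old C3/C4 diol into a terminal acetonide.

Step 23
Reactants: 34 bis-acetonide alkyne; 10 methyl chloroformate
Product: 36 bis-acetonide ynoate, via lithium acetylide 35 (not isolated)
Conditions: n-BuLi, THF, −78 °C; then ClCO2Me, −78 to 0 °C
Reagents that add atoms: none
Why: Acetylide acylation as in step 7 installs C1 and activates C8a≡C4a.

Step 24
Reactants: 36 bis-acetonide ynoate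
Product: 38 ent-ynoate aldehyde (enantiomer of 14), via terminal diol 37 (not isolated)
Conditions: H5IO6 (2 equiv), EtOAc, rt
Reagents that add atoms: none
Why: Periodic acid hydrolyses the less substituted terminal acetonide faster than the fully substituted internal one and cleaves the released glycol in the same flask, so the old lactone C3 becomes the C8 aldehyde on a quaternary, non-epimerisable carbon.

Step 25
Reactants: 38 ent-ynoate aldehyde
Product: 40 ring B iodo enoate carbinol (enantiomer of 16), via magnesium iodoallenolate 39 (not isolated)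
Conditions: MgI2·OEt2 (1.5 equiv), CH2Cl2, −20 to 0 °C, anhydrous; aq. NH4Cl
Reagents that add atoms: magnesium diiodide, [Mg+2].[I-].[I-]
Why: This is the iodide conjugate addition/aldol ring closure of step 9 run on the mirror-image substrate, forming C8–C8a and C4a–I with the C8 carbinol again left uncontrolled.

Step 26
Reactants: 40 iodo enoate carbinol
Product: 41 iodo diol (enantiomer of 17)
Conditions: i-Bu2AlH (3.5 equiv), CH2Cl2, −78 °C; aq. potassium sodium tartrate
Reagents that add atoms: none
Why: Enoate reduction to the allylic alcohol as in step 10.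

Step 27
Reactants: 41 iodo diol
Product: 42 C1 silyl ether (enantiomer of 18)
Conditions: t-BuMe2SiCl (1.05 equiv), imidazole, CH2Cl2, 0 °C
Reagents that add atoms: tert-butyldimethylsilyl chloride, CC(C)(C)[Si](C)(C)Cl
Why: Selective silylation of the primary allylic hydroxyl as in step 11.

Step 28
Reactants: 42 silyl ether
Product: 43 iodo enone (enantiomer of 19)
Conditions: Dess–Martin periodinane, pyridine, CH2Cl2, 0 °C to rt
Reagents that add atoms: none
Why: Oxidation of the C8 carbinol merges its epimers as in step 12.

Step 29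
Reactants: 43 iodo enone; 20 (E)-pent-2-en-4-yn-1-ol
Product: 44 enynyl enone (enantiomer of 21)
Conditions: Pd(PPh3)2Cl2 (5 mol %), CuI (10 mol %), Et3N, THF, rt
Reagents that add atoms: none
Why: Sonogashira coupling as in step 13 forms C4a–C4.

Step 30
Reactants: 44 enynyl enone
Product: 46 pyranone alcohol (enantiomer of 23), via hydroxymethyl ynenone 45 (not isolated)
Conditions: Bu4NF (1.1 equiv), THF, 0 °C to rt
Reagents that add atoms: none
Why: Desilylation and 6-endo oxa-Michael closure of pyran A as in step 14.

Step 31
Reactants: 46 pyranone alcohol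
Product: 47 allylic acetate
Conditions: Ac2O, pyridine, DMAP (cat.), CH2Cl2, 0 °C
Reagents that add atoms: acetic anhydride, CC(=O)OC(C)=O
Why: Acetylation of the only free hydroxyl installs the side-chain acetate of the target.

Step 32
Reactants: 47 allylic acetate
Product: 48 diol acetate (C6 and C7 hydroxyls free)
Conditions: CF3CO2H, H2O, CH2Cl2, 0 °C to rt
Reagents that add atoms: none
Why: Acetonide hydrolysis as in step 16, under which a primary allylic acetate on an electron-poor diene should not ionise.

Step 33
Reactants: 48 diol acetate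
Product: 49 dione half, (2E)-3-[(7S)-7-hydroxy-7-methyl-6,8-dioxo-5,6,7,8-tetrahydro-1H-isochromen-3-yl]prop-2-en-1-yl acetate
Conditions: 2-iodoxybenzoic acid (1.2 equiv), DMSO, rt; used directly
Reagents that add atoms: none
Why: IBX oxidises the secondary alcohol of a secondary/tertiary diol to the ketone without glycol cleavage, which removes the C6 stereocentre and leaves C5 as an acidic methylene between the C6 carbonyl and the C4a=C8a–C8=O enone.

Step 34
Reactants: 30 carbinol-half dienal; 49 dione half
Product: 50 coupled trienone (C7 hydroxyl free)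
Conditions: ethylenediammonium diacetate (10 mol %), 4 Å molecular sieves, CH2Cl2, rt
Reagents that add atoms: none
Why: Knoevenagel condensation of the vinylogous 1,3-dicarbonyl carbon C5 with the enal through its iminium ion should give the thermodynamic alkylidene, with the chain syn to the C6 carbonyl and away from C4–H, while the enal alkene stays E.

Step 35
Reactants: 50 coupled trienone; 28 aroyl chloride
Product: 51 fully silylated target
Conditions: 28 (3 equiv), DMAP, Et3N, CH2Cl2, rt to 35 °C
Reagents that add atoms: none
Why: With C5 now an alkylidene carbon, C7–OH is a non-enolisable tertiary carbinol between two carbonyl carbons and the only free hydroxyl, so DMAP-promoted acylation should occur there with retention.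

Step 36
Reactants: 51 fully silylated target
Product: 52 target (CNP0283591.2)
Conditions: HF·pyridine, pyridine, THF, 0 °C to rt
Reagents that add atoms: none
Why: Buffered fluoride cleaves the four aryl silyl ethers and the tertiary triethylsilyl ether and should leave the esters, the allylic acetate and the polyene untouched.

**Compound list**

1 | 2-C-methyl-D-erythrono-1,4-lactone, (3R,4R)-3,4-dihydroxy-3-methyloxolan-2-one | O=C1OC[C@@H](O)[C@@]1(C)O | starting material
2 | 2,3-O-isopropylidene-2-C-methyl-D-erythrono-1,4-lactone | O=C1OC[C@H]2OC(C)(C)O[C@@]12C | intermediate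
3 | 2,3-O-isopropylidene-2-C-methyl-D-erythrofuranose (lactol, both anomers) | OC1OC[C@H]2OC(C)(C)O[C@@]12C | intermediate
4 | [(4R,5S)-5-ethenyl-2,2,5-trimethyl-1,3-dioxolan-4-yl]methanol | OC[C@H]1OC(C)(C)O[C@@]1(C)C=C | intermediate
5 | [(4R,5S)-5-ethenyl-2,2,5-trimethyl-1,3-dioxolan-4-yl]methyl trifluoromethanesulfonate | O=S(=O)(OC[C@H]1OC(C)(C)O[C@@]1(C)C=C)C(F)(F)F | intermediate
6 | trimethylsilylacetylene | C#C[Si](C)(C)C | starting material
7 | lithium (trimethylsilyl)acetylide (formed in the flask) | [Li]C#C[Si](C)(C)C | intermediate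
8 | (4S,5R)-4-ethenyl-2,2,4-trimethyl-5-[3-(trimethylsilyl)prop-2-yn-1-yl]-1,3-dioxolane | C[Si](C)(C)C#CC[C@H]1OC(C)(C)O[C@@]1(C)C=C | intermediate
9 | (4S,5R)-4-ethenyl-2,2,4-trimethyl-5-(prop-2-yn-1-yl)-1,3-dioxolane | C#CC[C@H]1OC(C)(C)O[C@@]1(C)C=C | intermediate
10 | methyl chloroformate | COC(Cl)=O | starting material
11 | lithium acetylide of 9 (formed in the flask) | [Li]C#CC[C@H]1OC(C)(C)O[C@@]1(C)C=C | intermediate
12 | methyl 4-[(4R,5S)-5-ethenyl-2,2,5-trimethyl-1,3-dioxolan-4-yl]but-2-ynoate | COC(=O)C#CC[C@H]1OC(C)(C)O[C@@]1(C)C=C | intermediate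
13 | secondary ozonide (1,2,4-trioxolane) of 12, formed in the flask | COC(=O)C#CC[C@H]1OC(C)(C)O[C@@]1(C)C1OCOO1 | intermediate
14 | methyl 4-[(4R,5R)-5-formyl-2,2,5-trimethyl-1,3-dioxolan-4-yl]but-2-ynoate (ynoate aldehyde) | COC(=O)C#CC[C@H]1OC(C)(C)O[C@@]1(C)C=O | intermediate
15 | magnesium 3-iodoallenolate of 14 (iodomagnesium ketene acetal, formed in the flask) | COC(O[Mg]I)=C=C(I)C[C@H]1OC(C)(C)O[C@@]1(C)C=O | intermediate
16 | ring B' iodo enoate carbinol: methyl 4-hydroxy-6-iodo-2,2,3a-trimethyl-3a,4,7,7a-tetrahydro-1,3-benzodioxole-5-carboxylate, cis-fused, C6'/C7' as in 14, C8' carbinol as both epimers | COC(=O)C1=C(I)C[C@H]2OC(C)(C)O[C@@]2(C)C1O | intermediate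
17 | iodo diol: 16 with CH2OH in place of CO2Me | OCC1=C(I)C[C@H]2OC(C)(C)O[C@@]2(C)C1O | intermediate
18 | C1' tert-butyldimethylsilyl ether of 17 | CC(C)(C)[Si](C)(C)OCC1=C(I)C[C@H]2OC(C)(C)O[C@@]2(C)C1O | intermediate
19 | iodo enone: 18 with the C8' carbinol oxidised to the ketone | CC(C)(C)[Si](C)(C)OCC1=C(I)C[C@H]2OC(C)(C)O[C@@]2(C)C1=O | intermediate
20 | (E)-pent-2-en-4-yn-1-ol | C#C/C=C/CO | starting material
21 | enynyl enone: 19 with (E)-5-hydroxypent-3-en-1-ynyl at C4a' in place of iodine | CC(C)(C)[Si](C)(C)OCC1=C(C#C/C=C/CO)C[C@H]2OC(C)(C)O[C@@]2(C)C1=O | intermediate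
22 | hydroxymethyl ynenone: 21 without the silyl group (formed in the flask) | OCC1=C(C#C/C=C/CO)C[C@H]2OC(C)(C)O[C@@]2(C)C1=O | intermediate
23 | pyranone alcohol: (6R,7R)-3-[(E)-3-hydroxyprop-1-enyl]-6,7-(isopropylidenedioxy)-7-methyl-5,6,7,8-tetrahydro-1H-isochromen-8-one | OC/C=C/C1=CC2=C(CO1)C(=O)[C@]1(C)OC(C)(C)O[C@@H]1C2 | intermediate
24 | dienal acetonide: 23 with the side-chain CH2OH oxidised to CHO | O=C/C=C/C1=CC2=C(CO1)C(=O)[C@]1(C)OC(C)(C)O[C@@H]1C2 | intermediate
25 | (2E)-3-[(6R,7R)-6,7-dihydroxy-7-methyl-8-oxo-5,6,7,8-tetrahydro-1H-isochromen-3-yl]prop-2-enal | O=C/C=C/C1=CC2=C(CO1)C(=O)[C@](C)(O)[C@H](O)C2 | intermediate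
26 | orsellinic acid (2,4-dihydroxy-6-methylbenzoic acid) | Cc1cc(O)cc(O)c1C(=O)O | starting material
27 | tert-butyldimethylsilyl 2,4-bis(tert-butyldimethylsilyloxy)-6-methylbenzoate | Cc1cc(O[Si](C)(C)C(C)(C)C)cc(O[Si](C)(C)C(C)(C)C)c1C(=O)O[Si](C)(C)C(C)(C)C | intermediate
28 | 2,4-bis(tert-butyldimethylsilyloxy)-6-methylbenzoyl chloride | Cc1cc(O[Si](C)(C)C(C)(C)C)cc(O[Si](C)(C)C(C)(C)C)c1C(Cl)=O | intermediate
29 | C6' ester: 25 acylated at O6' with the bis-silylated orsellinoyl group, C7' hydroxyl free | O=C/C=C/C1=CC2=C(CO1)C(=O)[C@](C)(O)[C@H](OC(=O)c1c(C)cc(O[Si](C)(C)C(C)(C)C)cc1O[Si](C)(C)C(C)(C)C)C2 | intermediate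
30 | carbinol-half dienal: 29 with a triethylsilyl ether at O7' | O=C/C=C/C1=CC2=C(CO1)C(=O)[C@](C)(O[Si](CC)(CC)CC)[C@H](OC(=O)c1c(C)cc(O[Si](C)(C)C(C)(C)C)cc1O[Si](C)(C)C(C)(C)C)C2 | intermediate
31 | propargyl bromide | BrCC#C | starting material
32 | allenylzinc bromide (formed in the flask) | C=C=C[Zn]Br | intermediate
33 | homopropargylic diol: (1S)-1-[(4S,5R)-5-(hydroxymethyl)-2,2,4-trimethyl-1,3-dioxolan-4-yl]but-3-yn-1-ol | C#CC[C@H](O)[C@]1(C)OC(C)(C)O[C@@H]1CO | intermediate
34 | bis-acetonide alkyne: cis-dioxolane on O6/O7 carrying propargyl at C6 and, at C7, methyl and a 2,2-dimethyl-1,3-dioxolan-4-yl group | C#CC[C@@H]1OC(C)(C)O[C@]1(C)[C@H]1COC(C)(C)O1 | intermediate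
35 | lithium acetylide of 34 (formed in the flask) | [Li]C#CC[C@@H]1OC(C)(C)O[C@]1(C)[C@H]1COC(C)(C)O1 | intermediate
36 | bis-acetonide ynoate: 34 with CO2Me on the alkyne terminus | COC(=O)C#CC[C@@H]1OC(C)(C)O[C@]1(C)[C@H]1COC(C)(C)O1 | intermediate
37 | terminal diol: 36 after loss of the terminal acetonide (formed in the flask) | COC(=O)C#CC[C@@H]1OC(C)(C)O[C@]1(C)[C@H](O)CO | intermediate
38 | methyl 4-[(4S,5S)-5-formyl-2,2,5-trimethyl-1,3-dioxolan-4-yl]but-2-ynoate (enantiomer of 14) | COC(=O)C#CC[C@@H]1OC(C)(C)O[C@]1(C)C=O | intermediate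
39 | magnesium 3-iodoallenolate of 38 (formed in the flask) | COC(O[Mg]I)=C=C(I)C[C@@H]1OC(C)(C)O[C@]1(C)C=O | intermediate
40 | ring B iodo enoate carbinol (enantiomer of 16, C8 carbinol as both epimers) | COC(=O)C1=C(I)C[C@@H]2OC(C)(C)O[C@]2(C)C1O | intermediate
41 | iodo diol (enantiomer of 17) | OCC1=C(I)C[C@@H]2OC(C)(C)O[C@]2(C)C1O | intermediate
42 | C1 tert-butyldimethylsilyl ether (enantiomer of 18) | CC(C)(C)[Si](C)(C)OCC1=C(I)C[C@@H]2OC(C)(C)O[C@]2(C)C1O | intermediate
43 | iodo enone (enantiomer of 19) | CC(C)(C)[Si](C)(C)OCC1=C(I)C[C@@H]2OC(C)(C)O[C@]2(C)C1=O | intermediate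
44 | enynyl enone (enantiomer of 21) | CC(C)(C)[Si](C)(C)OCC1=C(C#C/C=C/CO)C[C@@H]2OC(C)(C)O[C@]2(C)C1=O | intermediate
45 | hydroxymethyl ynenone (enantiomer of 22, formed in the flask) | OCC1=C(C#C/C=C/CO)C[C@@H]2OC(C)(C)O[C@]2(C)C1=O | intermediate
46 | pyranone alcohol (enantiomer of 23; 6S,7S) | OC/C=C/C1=CC2=C(CO1)C(=O)[C@@]1(C)OC(C)(C)O[C@H]1C2 | intermediate
47 | allylic acetate of 46 | CC(=O)OC/C=C/C1=CC2=C(CO1)C(=O)[C@@]1(C)OC(C)(C)O[C@H]1C2 | intermediate
48 | (2E)-3-[(6S,7S)-6,7-dihydroxy-7-methyl-8-oxo-5,6,7,8-tetrahydro-1H-isochromen-3-yl]prop-2-en-1-yl acetate | CC(=O)OC/C=C/C1=CC2=C(CO1)C(=O)[C@@](C)(O)[C@@H](O)C2 | intermediate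
49 | dione half: (2E)-3-[(7S)-7-hydroxy-7-methyl-6,8-dioxo-5,6,7,8-tetrahydro-1H-isochromen-3-yl]prop-2-en-1-yl acetate | CC(=O)OC/C=C/C1=CC2=C(CO1)C(=O)[C@@](C)(O)C(=O)C2 | intermediate
50 | coupled trienone: C5 of 49 joined to the aldehyde carbon of 30 as C5=CH–CH=CH–C3', C7 hydroxyl free | CC(=O)OC/C=C/C1=CC2=C(CO1)C(=O)[C@@](C)(O)C(=O)/C2=C\C=C\C1=CC2=C(CO1)C(=O)[C@](C)(O[Si](CC)(CC)CC)[C@H](OC(=O)c1c(C)cc(O[Si](C)(C)C(C)(C)C)cc1O[Si](C)(C)C(C)(C)C)C2 | intermediate
51 | fully silylated target: 50 acylated at O7 with the bis-silylated orsellinoyl group | CC(=O)OC/C=C/C1=CC2=C(CO1)C(=O)[C@@](C)(OC(=O)c1c(C)cc(O[Si](C)(C)C(C)(C)C)cc1O[Si](C)(C)C(C)(C)C)C(=O)/C2=C\C=C\C1=CC2=C(CO1)C(=O)[C@](C)(O[Si](CC)(CC)CC)[C@H](OC(=O)c1c(C)cc(O[Si](C)(C)C(C)(C)C)cc1O[Si](C)(C)C(C)(C)C)C2 | intermediate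
52 | CNP0283591.2 (dione half 7S with O7 orsellinate and (E)-3-acetoxypropenyl at C3; carbinol half 6'R,7'R with O6' orsellinate and free C7' hydroxyl; linker C5=CH–CH=CH–C3') | CC(=O)OC/C=C/C1=CC2=C(CO1)C(=O)[C@@](C)(OC(=O)c1c(C)cc(O)cc1O)C(=O)/C2=C\C=C\C1=CC2=C(CO1)C(=O)[C@](C)(O)[C@H](OC(=O)c1c(C)cc(O)cc1O)C2 | target

**Totals and risks**

Total steps: 36. Longest linear sequence: 21 steps (1–16, 19, 20, 34, 35, 36).

Steps most likely to fail:

1. Step 9. The magnesium allenolate may be protonated, or iodide addition may reverse, faster than the allenolate reaches the hindered aldehyde, leaving acyclic β-iodo acrylate; the Lewis acid may also open the acetonide. Fallback: setting out from 14, the ring would be closed under palladium catalysis instead (LiBr, Pd(OAc)2, 2,2'-bipyridine, AcOH). Bromide should add to C4a' trans to palladium at C8a', and the alkenyl–palladium bond, held cis to the C5' tether, should add to the C8' aldehyde to give the bromo enoate carbinol F1. Copper-catalysed bromide–iodide exchange (CuI, NaI, N,N'-dimethylethylenediamine, dioxane) would then bring the route back at 16.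

2. Step 25. The same ring closure on the mirror-image substrate can fail in the same way. Fallback: setting out from 38, the same palladium-catalysed bromide addition/carbonyl insertion would give the bromo enoate carbinol F2, and the same copper-catalysed halide exchange would bring the route back at 40.

3. Step 14 (step 30 is the same reaction in the mirror-image series). The alkoxide may close at C4' instead (5-exo), leading to an alkylidene dihydrofuran and then a furan, or the basic fluoride may deprotonate C5' and isomerise the enyne. Fallback: setting out from 21, the oxygen at C3' would be fixed before ring closure. Pyrrolidine should add 1,6 to C3' to give the vinylogous amide F3. Aqueous AcOH in THF would then hydrolyse the enamine and the primary silyl ether to the hydroxy diketone F4, whose C1' hydroxyl and C3' ketone can condense only to the six-membered enol ether, which brings the route back at 23.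

Further compounds
F1 | step 9 | bromo enoate carbinol (16 with bromine in place of iodine) | COC(=O)C1=C(Br)C[C@H]2OC(C)(C)O[C@@]2(C)C1O
F2 | step 25 | bromo enoate carbinol (40 with bromine in place of iodine) | COC(=O)C1=C(Br)C[C@@H]2OC(C)(C)O[C@]2(C)C1O
F3 | step 14 | vinylogous amide (21 with pyrrolidine added at C3', C4'=C3' enamine) | CC(C)(C)[Si](C)(C)OCC1=C(C=C(N2CCCC2)/C=C/CO)C[C@H]2OC(C)(C)O[C@@]2(C)C1=O
F4 | step 14 | hydroxy diketone (C1' hydroxyl, C3' ketone, C4' methylene) | OCC1=C(CC(=O)/C=C/CO)C[C@H]2OC(C)(C)O[C@@]2(C)C1=O
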